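Assumption: the target SMILES has no stereocentre and no stereodescriptor, and the hindered quinone–quinone axis is not specified, so nothing stereochemical has to be set and the compound is made exactly as drawn.

**Retrosynthetic overview**
- The ring–ring C–C bond and one C–O bond per quinone ring are disconnected together, back to two molecules of C-methyl dihydropinosylvin (2-methyl-5-phenethylresorcinol), as in oxidative phenol coupling of a stilbenoid.
- Each resorcinol ring is opened by a polyketide-type aldol disconnection to an open-chain 2,4,6-triketone (a decarboxylated tetraketide equivalent), so both quinone rings and the bond between them trace back in one flask to two molecules of an acyclic triketone.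
- The triketone is cut into the 1,3-dianion of 3-methylpentane-2,4-dione and methyl 3-phenylpropanoate (a "starter unit" acylation).
- Ring order: the two phenyl rings are bought; the two oxygenated rings are closed by aldol aromatisation, then oxygenated to hydroxyquinones, then joined.

**Route**

Step 1
Reactants: 1 3-methylpentane-2,4-dione; 2 methyl 3-phenylpropanoate
Product: 4 3-methyl-8-phenyloctane-2,4,6-trione (keto–enol mixture, C3 racemic and enolisable), via dilithium dianion 3 (not isolated)
Conditions: 1 (2.0 equiv), LiN(i-Pr)2 (4.0 equiv), THF, 0 °C; then 2 (1.0 equiv), −78 → 0 °C; cold aq HCl to pH 4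
Reagents that add atoms: none
Why: Hauser–Harris γ-acylation (Claisen-type condensation) of a β-diketone 1,3-dianion: the terminal carbanion of 3 is the most nucleophilic site and attacks the ester carbonyl of 2, and the second equivalent of 3 deprotonates the more acidic triketone as it forms, protecting it as its enolate until the mild acid quench; no stereocentre of consequence is created.

Step 2
Reactants: 4 3-methyl-8-phenyloctane-2,4,6-trione (2 molecules per molecule of product)
Product: 7 5,5'-dihydroxy-6,6'-dimethyl-3,3'-bis(2-phenylethyl)-2,2'-bi(1,4-benzoquinone), via resorcinol 5 (not isolated), via hydroxyquinone 6 (not isolated)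
Conditions: KOH (6 equiv), degassed EtOH–H2O 4:1 (0.05 M), Ar, 40 °C; then O2 (1 atm), 0 °C → rt; then 1 M HCl
Reagents that add atoms: dioxygen, O=O
Why: Proposed new method: two known processes are run back to back in one alkaline medium. Under argon a Collie–Harris polyketide-type aldol condensation, dehydration and enolisation (C1 methyl enolate onto the C6 ketone) gives the dianion of resorcinol 5; the methyl terminus is the less hindered nucleophile and the alternative C7-to-C2 closure would give a crowded penta-substituted arene. Admitting O2 then starts the Beam-type alkaline autoxidation known for 2-substituted 5-alkylresorcinols such as cannabidiol, which oxygenates the position para to a phenoxide to give hydroxyquinone 6 and couples 6 with its reduced (semiquinone-level) form at the only free ring carbon, giving 7 after reoxidation. The closest known reaction types are the base cyclisation of 2,4,6-triketones to resorcinols and the oxidative phenol coupling of hydroxyhydroquinones; no stereocentre is formed and the axis is not controlled. Overall 2 × 4 + 5/2 O2 → 7 + 5 H2O.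

**Compound list**
1 | 3-methylpentane-2,4-dione | CC(=O)C(C)C(C)=O | starting material
2 | methyl 3-phenylpropanoate | COC(=O)CCc1ccccc1 | starting material
3 | dilithium 3-methylpenta-1,3-diene-2,4-diolate (1,3-dianion of 1) | C=C([O-])C(C)=C(C)[O-].[Li+].[Li+] | intermediate
4 | 3-methyl-8-phenyloctane-2,4,6-trione | CC(=O)C(C)C(=O)CC(=O)CCc1ccccc1 | intermediate
5 | 2-methyl-5-(2-phenylethyl)benzene-1,3-diol | Cc1c(O)cc(CCc2ccccc2)cc1O | intermediate
6 | 3-hydroxy-2-methyl-5-(2-phenylethyl)cyclohexa-2,5-diene-1,4-dione | CC1=C(O)C(=O)C(CCc2ccccc2)=CC1=O | intermediate
7 | 5,5'-dihydroxy-6,6'-dimethyl-3,3'-bis(2-phenylethyl)-2,2'-bi(1,4-benzoquinone) (CNP0136737.0) | CC1=C(O)C(=O)C(CCc2ccccc2)=C(C2=C(CCc3ccccc3)C(=O)C(O)=C(C)C2=O)C1=O | target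

**Totals**
Total step count: 2. Longest linear sequence: 2.

**Steps most likely to fail, with fallbacks**
The route has only two steps, so the three risk points are the two separable stages of step 2 and step 1.

Risk 1 is the oxygen stage of step 2: over-oxidation by the peroxide formed during autoxidation, or stalling at monomer 6. The fallback sets out from 4 and comes back at 7. The first stage of step 2 is run alone and quenched with acid under argon, so that 5 is isolated. Teuber oxidation of 5 with potassium nitrosodisulfonate, (KSO3)2NO, in KH2PO4-buffered water–acetone at 0 °C gives isolated 6. Half of 6 is reduced with Na2S2O4 to 3-methyl-6-(2-phenylethyl)benzene-1,2,4-triol F1. F1 and the remaining 6 (1:1) in degassed AcOH at rt undergo acid-promoted conjugate arylation at the only free carbon of each partner, the same position as in the air dimerisation of benzene-1,2,4-triol. This gives 3,3'-dimethyl-6,6'-bis(2-phenylethyl)-[1,1'-biphenyl]-2,2',4,4',5,5'-hexol F2, which Ag2O in CH2Cl2–MeOH oxidises to 7.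

Risk 2 is the ring-closure stage of step 2: the wrong aldol direction (C7 onto C2) or retro-Claisen cleavage by hydroxide. The fallback sets out from 4 and comes back at 5. Compound 4 is deprotonated three times with LiN(i-Pr)2 (3.3 equiv, THF, 0 °C; the third, kinetic deprotonation is at the terminal methyl) and carboxylated there with CO2, giving 4-methyl-3,5,7-trioxo-9-phenylnonanoic acid F3. In aqueous buffer at pH 7–9 at rt its doubly activated C2 methylene is the only competent nucleophile and closes onto C7 (Harris resorcylic acid cyclisation), giving 2,4-dihydroxy-3-methyl-6-(2-phenylethyl)benzoic acid F4. Heating F4 in water–DMSO at 100 °C decarboxylates it to 5, which then enters the O2 stage of step 2 (KOH, EtOH–H2O, O2, 0 °C) to reach 7.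

Risk 3 is step 1: proton transfer to, and self-condensation of, the enolisable ester, and the need for two equivalents of dianion. The fallback sets out from 1 and comes back at 4. Dianion 3 (from 1 and 2 equiv LiN(i-Pr)2, THF, 0 °C) is added at −78 °C to 3-phenylpropanal. This aldol addition has no leaving group and no acidic product, so the stoichiometry is 1:1, and it gives 6-hydroxy-3-methyl-8-phenyloctane-2,4-dione F5 as a diastereomer mixture, which does not matter. Dess–Martin periodinane in CH2Cl2 at rt oxidises the carbinol to the C6 ketone, giving 4.

**Further compounds**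
F1 | step 2 | 3-methyl-6-(2-phenylethyl)benzene-1,2,4-triol | Cc1c(O)cc(CCc2ccccc2)c(O)c1O
F2 | step 2 | 3,3'-dimethyl-6,6'-bis(2-phenylethyl)-[1,1'-biphenyl]-2,2',4,4',5,5'-hexol | Cc1c(O)c(O)c(CCc2ccccc2)c(-c2c(CCc3ccccc3)c(O)c(O)c(C)c2O)c1O
F3 | step 2 | 4-methyl-3,5,7-trioxo-9-phenylnonanoic acid | OC(=O)CC(=O)C(C)C(=O)CC(=O)CCc1ccccc1
F4 | step 2 | 2,4-dihydroxy-3-methyl-6-(2-phenylethyl)benzoic acid | Cc1c(O)cc(CCc2ccccc2)c(C(=O)O)c1O
F5 | step 1 | 6-hydroxy-3-methyl-8-phenyloctane-2,4-dione | CC(=O)C(C)C(=O)CC(O)CCc1ccccc1
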